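**Plan**
1. Numbering: benzofuranone O1, C2, C3, C3a, C4–C7, C7a; farnesyl = (2E,6E)-3,7,11-trimethyldodeca-2,6,10-trien-1-yl, C1'–C12'. Retrosynthetic cuts, in this order: C2–OH, O1–C7a, C2–C3, C2–C1'.
2. Enabling feature: O1 sits on arene carbon C7a, the neighbour of C3a, which carries the C3 carbonyl. The ring O1–C2–C3–C3a–C7a is therefore the C2-oxygenated form of a flat, achiral, aromatic 3-oxybenzofuran, and the O1–C7a bond of that benzofuran can be made from a ketone enolate oxygen and an ortho aryl bromide.
3. Forward: farnesyl bromide is joined to 1,3-dithiane (C1'–C2), and the lithiated product is added to the silyl-protected bromo aldehyde (C2–C3). The carbinol is silylated and the ketone unmasked. The benzene ring is bought, the furan ring is the only ring built (step 6), and C2 is oxygenated afterwards.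
4. Stereochemistry: both E-alkenes come with farnesyl bromide and are never touched, and the racemic carbinol centre vanishes on aromatisation. C2, the only stereocentre, is set by catalyst control in an AgOTf–BINAP O-nitroso aldol reaction on the planar benzofuran and stays locked as an anilinooxy ketal until the last step.

Key step: step 6

Assumption 1: the C2 hemiketal of the target can open to the achiral 1-(2,4-dihydroxyphenyl) 1,2-diketone, so it is taken to hold its configuration only in cold, neutral, base-free media; the free C2–OH is uncovered in the very last step and the product is isolated quickly and kept cold.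
Assumption 2: the sense of induction of AgOTf–BINAP on a 2,3-disubstituted benzofuran cannot be read from known cases; the enantiomer of BINAP that leads to (2S)-15 is assigned by a first run, and the route is written for it.

**Step 1**
Reactants: 1 2-bromo-4-hydroxybenzaldehyde
Product: 2 2-bromo-4-(triisopropylsilyloxy)benzaldehyde
Conditions: TIPSCl, imidazole, DMF, 0 °C → rt
Reagents that add atoms: triisopropylsilyl chloride, CC(C)[Si](Cl)(C(C)C)C(C)C
Why: Imidazole-promoted O-silylation of the acidic phenol is routine, and the bulky TIPS ether should stand organolithium, hot Cs2CO3 and AgOTf yet leave with buffered fluoride, so that no acid ever meets the farnesyl chain or the C2 ketal.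

**Step 2**
Reactants: 3 1,3-dithiane; 4 (2E,6E)-farnesyl bromide
Product: 6 2-[(2E,6E)-farnesyl]-1,3-dithiane, via 2-lithio-1,3-dithiane 5 (not isolated)
Conditions: n-BuLi, THF, −30 °C; then 4, −78 → 0 °C
Reagents that add atoms: none
Why: Corey–Seebach alkylation: the sulfur-stabilised carbanion 5 displaces the primary allylic bromide in an SN2 manner without allylic shift, so C1'–C2 is formed and both E-alkenes of 4 are carried over unchanged.

**Step 3**
Reactants: 6 2-[(2E,6E)-farnesyl]-1,3-dithiane; 2 2-bromo-4-(triisopropylsilyloxy)benzaldehyde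
Product: 9 rac-[2-bromo-4-(triisopropylsilyloxy)phenyl]{2-[(2E,6E)-farnesyl]-1,3-dithian-2-yl}methanol, via 2-lithio-2-farnesyl-1,3-dithiane 7 (not isolated), via lithium alkoxide 8 (not isolated)
Conditions: n-BuLi (1.0 equiv), THF, −30 → −20 °C; then 2, −78 °C; AcOH, −78 °C
Reagents that add atoms: none
Why: Corey–Seebach umpolung (acyl-anion addition to an aldehyde): the stabilised carbanion 7 adds to the non-enolisable aldehyde at −78 °C far faster than it could exchange with the aryl bromide, forming C2–C3, and the new carbinol centre is left racemic on purpose because step 6 flattens it.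

**Step 4**
Reactants: 9 rac-[2-bromo-4-(triisopropylsilyloxy)phenyl]{2-[(2E,6E)-farnesyl]-1,3-dithian-2-yl}methanol
Product: 10 rac-tert-butyldimethylsilyl ether of 9
Conditions: TBSOTf, 2,6-lutidine, CH2Cl2, 0 °C
Reagents that add atoms: tert-butyldimethylsilyl triflate, CC(C)(C)[Si](C)(C)OS(=O)(=O)C(F)(F)F
Why: Silylation with a silyl triflate and a hindered pyridine base reaches even this crowded secondary benzylic alcohol, and the TBS group is the one that later becomes the enol silane of the benzofuran.

**Step 5**
Reactants: 10 rac-tert-butyldimethylsilyl ether of 9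
Product: 11 rac-1-[2-bromo-4-(triisopropylsilyloxy)phenyl]-1-(tert-butyldimethylsilyloxy)-(4E,8E)-5,9,13-trimethyltetradeca-4,8,12-trien-2-one
Conditions: MeI, CaCO3, MeCN–THF–H2O (4:4:1), 40 °C
Reagents that add atoms: water, O
Why: Alkylative dithiane hydrolysis: S-methylation makes a sulfonium leaving group that water displaces under CaCO3 buffering, an unmasking free of oxidants and thiophilic metal salts that should spare the three alkenes, both silyl ethers and the position of the skipped C2'=C3' double bond.

**Step 6**
Reactants: 11 rac-1-[2-bromo-4-(triisopropylsilyloxy)phenyl]-1-(tert-butyldimethylsilyloxy)-(4E,8E)-5,9,13-trimethyltetradeca-4,8,12-trien-2-one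
Product: 13 2-[(2E,6E)-farnesyl]-3-(tert-butyldimethylsilyloxy)-6-(triisopropylsilyloxy)benzofuran, via cesium (E)-enolate 12 (not isolated)
Conditions: CuI (10 mol %), 1,10-phenanthroline (20 mol %), Cs2CO3 (2 equiv), 4 Å MS, toluene, 90 °C, Ar
Reagents that add atoms: none
Why: Cs2CO3 removes the benzylic, α-oxygenated C3–H of 11 to give the (E)-enolate 12, in which the C2 oxygen and the aryl ring lie cis. The phenanthroline-bound monovalent copper enolate inserts into the adjacent C7a–Br bond, and C–O reductive elimination from the six-membered trivalent copper oxametallacycle forges O1–C7a. The closest known reaction type is the copper-catalysed Ullmann-type intramolecular O-arylation of α-(2-haloaryl) ketone enolates, a standard benzofuran synthesis. One ring is closed, the furan ring O1–C2–C3–C3a–C7a, formally in a 5-(enolendo)-exo-trig mode, and aromatisation makes the closure irreversible. No stereocentre is formed, and the racemic carbinol carbon of 11 becomes the planar C3, so its configuration is of no account. The step needs O-arylation instead of C-arylation through C1' (which would give a 2-indanone) and ring closure faster than the drift of the skipped C2'=C3' enone into conjugation: copper binds the hard enolate oxygen, the bromide sits exactly ortho to the enolate-bearing carbon, kinetic reprotonation of the extended enolate at C1' merely returns 11, and dry Cs2CO3 with sieves at 90 °C spares both silyl groups.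

**Step 7**
Reactants: 13 2-[(2E,6E)-farnesyl]-3-(tert-butyldimethylsilyloxy)-6-(triisopropylsilyloxy)benzofuran
Product: 15 (2S)-2-(anilinooxy)-2-[(2E,6E)-farnesyl]-6-(triisopropylsilyloxy)benzofuran-3(2H)-one, via N-silyl adduct 14 (not isolated)
Conditions: AgOTf (10 mol %), BINAP (10 mol %) of the handedness that delivers the 2S ketal, PhNO (1.0 equiv, slow addition), THF, −78 °C; pH 7 buffer
Reagents that add atoms: nitrosobenzene, O=Nc1ccccc1
Why: Proposed new method: the 1:1 complex of AgOTf and BINAP should bind nitrosobenzene through nitrogen and so leave its oxygen as the electrophilic end, the only nucleophilic carbon of 13 (C2, pushed by the C3 siloxy oxygen) attacks that oxygen in a Mukaiyama-type step on its Si face (O1 > C3 > C1') inside the chiral pocket, which is catalyst control of the new C2 centre, the silyl group then moves from the C3 oxocarbenium oxygen to the anilide nitrogen to give 14 and free the catalyst, and the crowded, fully substituted C2 favours the slim O terminus over the phenyl-bearing N terminus; the closest known reaction type is the BINAP–AgOTf-catalysed enantioselective O-nitroso aldol reaction of tin enolates and its silver-catalysed variant with silyl enol ethers, what is new being an aromatic 3-siloxybenzofuran as donor and a ketal carbon as the centre formed.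

**Step 8**
Reactants: 15 (2S)-2-(anilinooxy)-2-[(2E,6E)-farnesyl]-6-(triisopropylsilyloxy)benzofuran-3(2H)-one
Product: 16 (2S)-2-(anilinooxy)-2-[(2E,6E)-farnesyl]-6-hydroxybenzofuran-3(2H)-one
Conditions: TBAF, AcOH (1:1), THF, 0 °C
Reagents that add atoms: none
Why: Fluoride-induced cleavage of an aryl silyl ether whose phenoxide is stabilised by the para C3 carbonyl is fast at 0 °C, acetic acid keeps the medium from turning basic (no retro-nitroso aldol), and C2 cannot epimerise since it is a full ketal at this stage.

**Step 9**
Reactants: 16 (2S)-2-(anilinooxy)-2-[(2E,6E)-farnesyl]-6-hydroxybenzofuran-3(2H)-one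
Product: 17 (2R)-2-[(2E,6E)-farnesyl]-2,6-dihydroxybenzofuran-3(2H)-one (CNP0212006.1)
Conditions: CuSO4 (0.3 equiv), MeOH, 0 °C
Reagents that add atoms: none
Why: CuSO4-catalysed N–O cleavage of α-aminooxy ketones breaks only the N–O bond, so the C2–O bond and its configuration are retained (the descriptor changes from S to R merely because OH ranks below O1), and the labile hemiketal appears only in this cold, base-free last step.

**Compound list**
1 | 2-bromo-4-hydroxybenzaldehyde | O=Cc1ccc(O)cc1Br | starting material
2 | 2-bromo-4-(triisopropylsilyloxy)benzaldehyde | O=Cc1ccc(O[Si](C(C)C)(C(C)C)C(C)C)cc1Br | intermediate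
3 | 1,3-dithiane | C1CSCSC1 | starting material
4 | (2E,6E)-farnesyl bromide | CC(C)=CCC/C(C)=C/CC/C(C)=C/CBr | starting material
5 | 2-lithio-1,3-dithiane | [Li]C1SCCCS1 | intermediate
6 | 2-[(2E,6E)-farnesyl]-1,3-dithiane | CC(C)=CCC/C(C)=C/CC/C(C)=C/CC1SCCCS1 | intermediate
7 | 2-lithio-2-[(2E,6E)-farnesyl]-1,3-dithiane | CC(C)=CCC/C(C)=C/CC/C(C)=C/CC1([Li])SCCCS1 | intermediate
8 | lithium alkoxide of 9 (racemic) | CC(C)=CCC/C(C)=C/CC/C(C)=C/CC1(SCCCS1)C([O-])c1ccc(O[Si](C(C)C)(C(C)C)C(C)C)cc1Br.[Li+] | intermediate
9 | rac-[2-bromo-4-(triisopropylsilyloxy)phenyl]{2-[(2E,6E)-farnesyl]-1,3-dithian-2-yl}methanol | CC(C)=CCC/C(C)=C/CC/C(C)=C/CC1(SCCCS1)C(O)c1ccc(O[Si](C(C)C)(C(C)C)C(C)C)cc1Br | intermediate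
10 | rac-tert-butyldimethylsilyl ether of 9 | CC(C)=CCC/C(C)=C/CC/C(C)=C/CC1(SCCCS1)C(O[Si](C)(C)C(C)(C)C)c1ccc(O[Si](C(C)C)(C(C)C)C(C)C)cc1Br | intermediate
11 | rac-1-[2-bromo-4-(triisopropylsilyloxy)phenyl]-1-(tert-butyldimethylsilyloxy)-(4E,8E)-5,9,13-trimethyltetradeca-4,8,12-trien-2-one | CC(C)=CCC/C(C)=C/CC/C(C)=C/CC(=O)C(O[Si](C)(C)C(C)(C)C)c1ccc(O[Si](C(C)C)(C(C)C)C(C)C)cc1Br | intermediate
12 | cesium (E)-enolate of 11 (C2 oxygen cis to the aryl ring) | CC(C)=CCC/C(C)=C/CC/C(C)=C/C/C([O-])=C(\O[Si](C)(C)C(C)(C)C)c1ccc(O[Si](C(C)C)(C(C)C)C(C)C)cc1Br.[Cs+] | intermediate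
13 | 2-[(2E,6E)-farnesyl]-3-(tert-butyldimethylsilyloxy)-6-(triisopropylsilyloxy)benzofuran | CC(C)=CCC/C(C)=C/CC/C(C)=C/Cc1oc2cc(O[Si](C(C)C)(C(C)C)C(C)C)ccc2c1O[Si](C)(C)C(C)(C)C | intermediate
14 | (2S)-2-{[N-(tert-butyldimethylsilyl)anilino]oxy}-2-[(2E,6E)-farnesyl]-6-(triisopropylsilyloxy)benzofuran-3(2H)-one | CC(C)=CCC/C(C)=C/CC/C(C)=C/C[C@@]1(ON(c2ccccc2)[Si](C)(C)C(C)(C)C)Oc2cc(O[Si](C(C)C)(C(C)C)C(C)C)ccc2C1=O | intermediate
15 | (2S)-2-(anilinooxy)-2-[(2E,6E)-farnesyl]-6-(triisopropylsilyloxy)benzofuran-3(2H)-one | CC(C)=CCC/C(C)=C/CC/C(C)=C/C[C@@]1(ONc2ccccc2)Oc2cc(O[Si](C(C)C)(C(C)C)C(C)C)ccc2C1=O | intermediate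
16 | (2S)-2-(anilinooxy)-2-[(2E,6E)-farnesyl]-6-hydroxybenzofuran-3(2H)-one | CC(C)=CCC/C(C)=C/CC/C(C)=C/C[C@@]1(ONc2ccccc2)Oc2cc(O)ccc2C1=O | intermediate
17 | (2R)-2-[(2E,6E)-farnesyl]-2,6-dihydroxybenzofuran-3(2H)-one | CC(C)=CCC/C(C)=C/CC/C(C)=C/C[C@@]1(O)Oc2cc(O)ccc2C1=O | target

**Total step count:** 9. **Longest linear sequence:** 8 (steps 2–9 from 1,3-dithiane and farnesyl bromide; equally steps 1 and 3–9 from the aldehyde).

**Steps most likely to fail**

1. Step 7 (Proposed new method). Four things may go wrong:
   - weak facial discrimination on the flat benzofuran;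
   - a racemic background reaction catalysed by silyl triflate released when silyl transfer to nitrogen lags;
   - attack at the nitrogen end of nitrosobenzene;
   - no turnover with the bulky silyl group.

   The fallback uses known chemistry, with resolution in place of asymmetric catalysis, and sets out from 13. A Rubottom-type oxidation with neutral 2-(phenylsulfonyl)-3-phenyloxaziridine in CHCl3 at rt leaves isolated trisubstituted alkenes alone. After the usual silyl shift it should give racemic 2-(tert-butyldimethylsilyloxy)-2-[(2E,6E)-farnesyl]-6-(triisopropylsilyloxy)benzofuran-3(2H)-one F1. As a full ketal this compound cannot racemise, and preparative chromatography on a chiral stationary phase separates it to give the (2S)-silyl ketal F2. HF·pyridine with extra pyridine in THF at 0 °C then removes both silyl groups, and the route is rejoined at 17.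

2. Step 6. Four things may go wrong:
   - enolisation toward C1' followed by drift of the skipped enone into conjugation;
   - C-arylation through C1';
   - shuttling of the silyl group between the two oxygens of the enediolate;
   - loss of silyl groups to adventitious hydroxide.

   The fallback sets out from 11 and avoids any base stronger than acetate or perborate. Miyaura borylation (B2pin2, PdCl2(dppf), KOAc, dioxane, 80 °C) should give the pinacol boronate F3. Oxidation with NaBO3·4H2O in THF–H2O at rt makes the O1–C7a bond by boron-to-oxygen migration and gives the phenol F4, which equilibrates with its five-membered cyclic hemiketal. Catalytic PPTS with 4 Å MS in toluene at 50 °C brings about the classical cyclodehydration, with ring closure at O1–C2, and the route is rejoined at 13.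

3. Step 9. Configuration at C2 may erode by ring–chain tautomerism while the free hemiketal, with its acidic 6-OH, sits in methanol with the divalent copper salt, and the hemiketal may exchange with methanol. The fallback sets out from 15 and changes which lock is opened last. The CuSO4/MeOH cleavage is run on 15, where no acidic phenol is present. The resulting hemiketal (2R)-2-[(2E,6E)-farnesyl]-2-hydroxy-6-(triisopropylsilyloxy)benzofuran-3(2H)-one F5 is capped at once with TESOTf and 2,6-lutidine in CH2Cl2 at −78 °C to give the (2S)-triethylsilyl ketal F6. This ketal is configurationally locked, so its enantiomeric purity can be checked and, if needed, restored on a chiral stationary phase. HF·pyridine with extra pyridine in THF at −20 °C then removes both silyl groups in an aprotic, metal-free medium, and the route is rejoined at 17.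

**Further compounds**
F1 | step 7 | rac-2-(tert-butyldimethylsilyloxy)-2-[(2E,6E)-farnesyl]-6-(triisopropylsilyloxy)benzofuran-3(2H)-one | CC(C)=CCC/C(C)=C/CC/C(C)=C/CC1(O[Si](C)(C)C(C)(C)C)Oc2cc(O[Si](C(C)C)(C(C)C)C(C)C)ccc2C1=O
F2 | step 7 | (2S)-2-(tert-butyldimethylsilyloxy)-2-[(2E,6E)-farnesyl]-6-(triisopropylsilyloxy)benzofuran-3(2H)-one | CC(C)=CCC/C(C)=C/CC/C(C)=C/C[C@@]1(O[Si](C)(C)C(C)(C)C)Oc2cc(O[Si](C(C)C)(C(C)C)C(C)C)ccc2C1=O
F3 | step 6 | rac-1-(tert-butyldimethylsilyloxy)-1-[2-(4,4,5,5-tetramethyl-1,3,2-dioxaborolan-2-yl)-4-(triisopropylsilyloxy)phenyl]-(4E,8E)-5,9,13-trimethyltetradeca-4,8,12-trien-2-one | CC(C)=CCC/C(C)=C/CC/C(C)=C/CC(=O)C(O[Si](C)(C)C(C)(C)C)c1ccc(O[Si](C(C)C)(C(C)C)C(C)C)cc1B1OC(C)(C)C(C)(C)O1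
F4 | step 6 | rac-1-(tert-butyldimethylsilyloxy)-1-[2-hydroxy-4-(triisopropylsilyloxy)phenyl]-(4E,8E)-5,9,13-trimethyltetradeca-4,8,12-trien-2-one | CC(C)=CCC/C(C)=C/CC/C(C)=C/CC(=O)C(O[Si](C)(C)C(C)(C)C)c1ccc(O[Si](C(C)C)(C(C)C)C(C)C)cc1O
F5 | step 9 | (2R)-2-[(2E,6E)-farnesyl]-2-hydroxy-6-(triisopropylsilyloxy)benzofuran-3(2H)-one | CC(C)=CCC/C(C)=C/CC/C(C)=C/C[C@@]1(O)Oc2cc(O[Si](C(C)C)(C(C)C)C(C)C)ccc2C1=O
F6 | step 9 | (2S)-2-[(2E,6E)-farnesyl]-2-(triethylsilyloxy)-6-(triisopropylsilyloxy)benzofuran-3(2H)-one | CC(C)=CCC/C(C)=C/CC/C(C)=C/C[C@@]1(O[Si](CC)(CC)CC)Oc2cc(O[Si](C(C)C)(C(C)C)C(C)C)ccc2C1=O
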